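**Retrosynthetic overview**

- Target 18 ⇒ octa-O-benzyl flavan-3-ol 17 (global hydrogenolysis) ⇒ achiral 2-aryl-4H-chromene 15, by taking apart the C2–H and C3–O bonds (syn H/B addition, then C–B to C–O oxidation).
- 15 ⇒ flavylium chloride 14 (hydride at C4) ⇒ aldehyde 7 + methyl ketone 12 (C3–C4 by aldol condensation, O1–C2 by cyclodehydration); each partner already carries its tri-O-benzylgallate.
- The strategy rests on two features. First, C2 (bearing O1 and ring B) and C3 (bearing OH) of ring C are adjacent and trans, which is the footprint of a syn H–B addition across a C2=C3 enol ether. Second, in ring A the oxygen O7 is para to C4a while O1 and O5 are ortho, so the 7-gallate can be fixed on the para hydroxyl of a phloroglucinaldehyde and the 4'-gallate on the acetophenone.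
- Ring order: rings A, B and both galloyl rings are bought. Ring C is the only ring made: it is closed as an aromatic pyrylium (step 10) and dearomatised in two stages (steps 11 and 12).

Key step: step 12

Assumption: IpcBH2 of high enantiomeric purity, made beforehand from (+)-α-pinene, is at hand as a titrated THF solution; O5 is carried as a benzyl ether because direct mono-acylation of 2,4,6-trihydroxybenzaldehyde cannot be relied on to single out the 4-hydroxyl.

**Route**

Step 1
Reactants: 1 3,4,5-tris(benzyloxy)benzoic acid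
Product: 2 3,4,5-tris(benzyloxy)benzoyl chloride
Conditions: (COCl)2, DMF (cat.), CH2Cl2, 0 °C to rt; evaporation
Reagents that add atoms: oxalyl chloride, O=C(Cl)C(Cl)=O
Why: Acid chloride formation through the chloroiminium (Vilsmeier-type) activation is neutral enough to leave the three benzyl ethers untouched.

Step 2
Reactants: 3 2,4,6-trihydroxybenzaldehyde
Product: 4 2-hydroxy-4,6-bis(methoxymethoxy)benzaldehyde
Conditions: MOMCl (2.1 equiv), i-Pr2NEt, CH2Cl2, 0 °C to rt
Reagents that add atoms: chloromethyl methyl ether, COCCl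
Why: Williamson-type O-alkylation (MOM ether formation) takes the two hydroxyls that are not held in the hydrogen bond to the formyl oxygen, so the same bis-ether results whichever reacts first and the chelated ortho hydroxyl is left over.

Step 3
Reactants: 4 2-hydroxy-4,6-bis(methoxymethoxy)benzaldehyde
Product: 5 2-(benzyloxy)-4,6-bis(methoxymethoxy)benzaldehyde
Conditions: BnBr, K2CO3, DMF, 50 °C
Reagents that add atoms: benzyl bromide, BrCc1ccccc1
Why: Williamson ether synthesis under mildly forcing conditions benzylates the remaining chelated phenol, the oxygen that becomes O5 of the flavan.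

Step 4
Reactants: 5 2-(benzyloxy)-4,6-bis(methoxymethoxy)benzaldehyde
Product: 6 2-(benzyloxy)-4,6-dihydroxybenzaldehyde
Conditions: HCl (cat.), MeOH, 45 °C; aqueous work-up
Reagents that add atoms: none
Why: Acid-catalysed acetal methanolysis removes both MOM groups while the benzyl aryl ether is stable to dilute HCl, leaving one hydroxyl chelated ortho to the formyl group and one free para to it.

Step 5
Reactants: 6 2-(benzyloxy)-4,6-dihydroxybenzaldehyde; 2 3,4,5-tris(benzyloxy)benzoyl chloride
Product: 7 3-(benzyloxy)-4-formyl-5-hydroxyphenyl 3,4,5-tris(benzyloxy)benzoate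
Conditions: 2 (1.0 equiv, slow addition), i-Pr2NEt (1.1 equiv), CH2Cl2/THF, −20 to 0 °C
Reagents that add atoms: none
Why: Regioselective phenol acylation with an acid chloride and amine base: the para hydroxyl is the more acidic and unchelated one and is esterified, while the ortho hydroxyl stays tied up in its hydrogen bond to the aldehyde, as in 2,4-dihydroxybenzaldehyde.

Step 6
Reactants: 8 3,4-dihydroxyacetophenone
Product: 9 1-[3-hydroxy-4-(4-methoxybenzyloxy)phenyl]ethanone
Conditions: PMBCl (1.1 equiv), NaHCO3, NaI (cat.), DMF, 40 °C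
Reagents that add atoms: 4-methoxybenzyl chloride, COc1ccc(CCl)cc1
Why: Regioselective Williamson alkylation: the weak base ionises only the 4-hydroxyl, which is para to the acetyl group and the more acidic, so the PMB group goes there.

Step 7
Reactants: 9 1-[3-hydroxy-4-(4-methoxybenzyloxy)phenyl]ethanone
Product: 10 1-[3-(benzyloxy)-4-(4-methoxybenzyloxy)phenyl]ethanone
Conditions: BnBr, K2CO3, DMF, rt
Reagents that add atoms: benzyl bromide, BrCc1ccccc1
Why: Williamson ether synthesis on the one remaining phenol.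

Step 8
Reactants: 10 1-[3-(benzyloxy)-4-(4-methoxybenzyloxy)phenyl]ethanone
Product: 11 1-[3-(benzyloxy)-4-hydroxyphenyl]ethanone
Conditions: TFA, anisole, CH2Cl2, 0 °C
Reagents that add atoms: none
Why: Acidolysis of the PMB aryl ether (SN1 cleavage, the cation being trapped by anisole in a Friedel–Crafts alkylation) leaves the less labile benzyl ether in place.

Step 9
Reactants: 11 1-[3-(benzyloxy)-4-hydroxyphenyl]ethanone; 2 3,4,5-tris(benzyloxy)benzoyl chloride
Product: 12 4-acetyl-2-(benzyloxy)phenyl 3,4,5-tris(benzyloxy)benzoate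
Conditions: Et3N, DMAP (cat.), CH2Cl2, 0 °C to rt
Reagents that add atoms: none
Why: DMAP-catalysed acyl transfer esterifies the only phenol.

Step 10
Reactants: 7 3-(benzyloxy)-4-formyl-5-hydroxyphenyl 3,4,5-tris(benzyloxy)benzoate; 12 4-acetyl-2-(benzyloxy)phenyl 3,4,5-tris(benzyloxy)benzoate
Product: 14 5-(benzyloxy)-2-{3-(benzyloxy)-4-[3,4,5-tris(benzyloxy)benzoyloxy]phenyl}-7-[3,4,5-tris(benzyloxy)benzoyloxy]chromenylium chloride (flavylium chloride), via 2-hydroxychalcone 13 (not isolated)
Conditions: dry HCl (g), EtOAc, 0 to 4 °C, 48 h; then Et2O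
Reagents that add atoms: hydrogen chloride, Cl
Why: Acid-mediated flavylium synthesis: Claisen–Schmidt-type aldol condensation of the methyl ketone with the aldehyde gives chalcone 13, whose free ortho hydroxyl adds 6-exo-trig to the protonated ketone and loses water to give the aromatic benzopyrylium; aryl esters and benzyl ethers should tolerate dry HCl in the cold, and precipitation removes the salt from the equilibria.

Step 11
Reactants: 14 flavylium chloride
Product: 15 5-(benzyloxy)-2-{3-(benzyloxy)-4-[3,4,5-tris(benzyloxy)benzoyloxy]phenyl}-4H-chromen-7-yl 3,4,5-tris(benzyloxy)benzoate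
Conditions: Hantzsch ester (diethyl 2,6-dimethyl-1,4-dihydropyridine-3,5-dicarboxylate, 1.1 equiv), 2,6-lutidine (1.1 equiv), CH2Cl2/MeCN, 0 °C, dark; 14 added slowly
Reagents that add atoms: none
Why: Hydride transfer from an NADH-type 1,4-dihydropyridine to C4 of the benzopyrylium, its soft and unhindered position, gives the 4H-chromene; inverse addition keeps the cation away from the enol ether product, and the lutidine takes up HCl so that no acid remains to protonate C3 and open the way to over-reduction.

Step 12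
Reactants: 15 2-aryl-4H-chromene
Product: 17 (2R,3S)-5-(benzyloxy)-2-{3-(benzyloxy)-4-[3,4,5-tris(benzyloxy)benzoyloxy]phenyl}-3-hydroxy-3,4-dihydro-2H-chromen-7-yl 3,4,5-tris(benzyloxy)benzoate, via C3-alkylborane 16 (not isolated)
Conditions: IpcBH2 [from (+)-α-pinene] (1.5 equiv), THF, −25 to 0 °C; then MeOH, pH 7 phosphate buffer, 30% H2O2, 0 °C to rt
Reagents that add atoms: hydrogen peroxide, OO
Why: Proposed new method: IpcBH2 should add across the C2=C3 enol ether of the flat, achiral 15 through a four-centre transition state, with boron going to C3 (the β-carbon of both the enol ether and the styrene) and hydride to C2 on the same face, so that aryl and boron are trans in 16; buffered peroxide then replaces boron by hydroxyl with retention to give the 2,3-trans flavan-3-ol. The closest known reactions are the IpcBH2 hydroboration–oxidation of 1-arylcycloalkenes to trans-2-arylcycloalkanols, the asymmetric hydroboration of cyclic enol ethers with pinene-derived boranes, and the racemic borane hydroboration–oxidation of 4H-flavenes to 2,3-trans-flavan-3-ols. No ring is closed, since ring C is already in place. C2 (R) and C3 (S) are both created here: their relative configuration follows from the syn addition and the retentive oxidation, and their absolute configuration from the isopinocampheyl group, the reagent from (+)-α-pinene being the one that turns 1-arylcycloalkenes into (1S,2R)-trans-2-arylcycloalkanols, a sense that maps onto (2R,3S) here (if the ring oxygen inverts the facial preference, the reagent from (−)-α-pinene is used). The step needs C3 regioselectivity, secured by the concurring polarisation of the alkene by O1 and the aryl group, and enantioface selectivity, for which a trisubstituted, aryl-bearing cyclic alkene is the best substrate class of this borane; low temperature and the neutral oxidation should keep the β-aryloxy borane from eliminating toward O1 and spare the aryl gallates.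

Step 13
Reactants: 17 octa-O-benzyl (2R,3S)-flavan-3-ol
Product: 18 catechin 7,4'-di-O-gallate, (2R,3S)-2-[3-hydroxy-4-(3,4,5-trihydroxybenzoyloxy)phenyl]-3,5-dihydroxy-3,4-dihydro-2H-chromen-7-yl 3,4,5-trihydroxybenzoate
Conditions: H2 (1 atm), Pd(OH)2 on carbon, THF/MeOH, rt; filtration, concentration below 30 °C
Reagents that add atoms: none
Why: Catalytic hydrogenolysis cleaves the eight benzyl aryl ethers while the aryl esters, the C2–O1 bond and both stereocentres should stay untouched under neutral conditions at room temperature, and the base-free work-up avoids 4' to 3' galloyl migration on the catechol.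

**Compound list**

1 | 3,4,5-tris(benzyloxy)benzoic acid | OC(=O)c1cc(OCc2ccccc2)c(OCc2ccccc2)c(OCc2ccccc2)c1 | starting material
2 | 3,4,5-tris(benzyloxy)benzoyl chloride | ClC(=O)c1cc(OCc2ccccc2)c(OCc2ccccc2)c(OCc2ccccc2)c1 | intermediate
3 | 2,4,6-trihydroxybenzaldehyde | O=Cc1c(O)cc(O)cc1O | starting material
4 | 2-hydroxy-4,6-bis(methoxymethoxy)benzaldehyde | O=Cc1c(O)cc(OCOC)cc1OCOC | intermediate
5 | 2-(benzyloxy)-4,6-bis(methoxymethoxy)benzaldehyde | O=Cc1c(OCc2ccccc2)cc(OCOC)cc1OCOC | intermediate
6 | 2-(benzyloxy)-4,6-dihydroxybenzaldehyde | O=Cc1c(OCc2ccccc2)cc(O)cc1O | intermediate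
7 | 3-(benzyloxy)-4-formyl-5-hydroxyphenyl 3,4,5-tris(benzyloxy)benzoate (ring A aldehyde) | O=Cc1c(O)cc(OC(=O)c2cc(OCc3ccccc3)c(OCc3ccccc3)c(OCc3ccccc3)c2)cc1OCc1ccccc1 | intermediate
8 | 3,4-dihydroxyacetophenone | CC(=O)c1ccc(O)c(O)c1 | starting material
9 | 1-[3-hydroxy-4-(4-methoxybenzyloxy)phenyl]ethanone | CC(=O)c1ccc(OCc2ccc(OC)cc2)c(O)c1 | intermediate
10 | 1-[3-(benzyloxy)-4-(4-methoxybenzyloxy)phenyl]ethanone | CC(=O)c1ccc(OCc2ccc(OC)cc2)c(OCc2ccccc2)c1 | intermediate
11 | 1-[3-(benzyloxy)-4-hydroxyphenyl]ethanone | CC(=O)c1ccc(O)c(OCc2ccccc2)c1 | intermediate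
12 | 4-acetyl-2-(benzyloxy)phenyl 3,4,5-tris(benzyloxy)benzoate (ring B ketone) | CC(=O)c1ccc(OC(=O)c2cc(OCc3ccccc3)c(OCc3ccccc3)c(OCc3ccccc3)c2)c(OCc2ccccc2)c1 | intermediate
13 | (E)-2-hydroxychalcone from 7 and 12: 3-[2-(benzyloxy)-6-hydroxy-4-(tri-O-benzylgalloyloxy)phenyl]-1-[3-(benzyloxy)-4-(tri-O-benzylgalloyloxy)phenyl]prop-2-en-1-one | O=C(/C=C/c1c(O)cc(OC(=O)c2cc(OCc3ccccc3)c(OCc3ccccc3)c(OCc3ccccc3)c2)cc1OCc1ccccc1)c1ccc(OC(=O)c2cc(OCc3ccccc3)c(OCc3ccccc3)c(OCc3ccccc3)c2)c(OCc2ccccc2)c1 | intermediate
14 | 5-(benzyloxy)-2-{3-(benzyloxy)-4-[3,4,5-tris(benzyloxy)benzoyloxy]phenyl}-7-[3,4,5-tris(benzyloxy)benzoyloxy]chromenylium chloride | O=C(Oc1cc(OCc3ccccc3)c2ccc(-c3ccc(OC(=O)c4cc(OCc5ccccc5)c(OCc5ccccc5)c(OCc5ccccc5)c4)c(OCc4ccccc4)c3)[o+]c2c1)c1cc(OCc2ccccc2)c(OCc2ccccc2)c(OCc2ccccc2)c1.[Cl-] | intermediate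
15 | 5-(benzyloxy)-2-{3-(benzyloxy)-4-[3,4,5-tris(benzyloxy)benzoyloxy]phenyl}-4H-chromen-7-yl 3,4,5-tris(benzyloxy)benzoate (achiral 4H-flavene) | O=C(Oc1cc(OCc3ccccc3)c2c(c1)OC(c1ccc(OC(=O)c3cc(OCc4ccccc4)c(OCc4ccccc4)c(OCc4ccccc4)c3)c(OCc3ccccc3)c1)=CC2)c1cc(OCc2ccccc2)c(OCc2ccccc2)c(OCc2ccccc2)c1 | intermediate
16 | 2,3-trans C3-borane of the flavan: hydrido(isopinocampheyl)boryl group in place of the 3-OH of 17, same spatial arrangement at C2 and C3 (formally 2S,3S by the sequence rule) | O=C(Oc1cc(OCc3ccccc3)c2c(c1)O[C@H](c1ccc(OC(=O)c3cc(OCc4ccccc4)c(OCc4ccccc4)c(OCc4ccccc4)c3)c(OCc3ccccc3)c1)[C@@H]([BH][C@@H]5C[C@@H]6C[C@H]([C@H]5C)C6(C)C)C2)c1cc(OCc2ccccc2)c(OCc2ccccc2)c(OCc2ccccc2)c1 | intermediate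
17 | (2R,3S)-5-(benzyloxy)-2-{3-(benzyloxy)-4-[3,4,5-tris(benzyloxy)benzoyloxy]phenyl}-3-hydroxy-3,4-dihydro-2H-chromen-7-yl 3,4,5-tris(benzyloxy)benzoate | O=C(Oc1cc(OCc3ccccc3)c2c(c1)O[C@H](c1ccc(OC(=O)c3cc(OCc4ccccc4)c(OCc4ccccc4)c(OCc4ccccc4)c3)c(OCc3ccccc3)c1)[C@@H](O)C2)c1cc(OCc2ccccc2)c(OCc2ccccc2)c(OCc2ccccc2)c1 | intermediate
18 | catechin 7,4'-di-O-gallate, (2R,3S) | O=C(Oc1cc(O)c2c(c1)O[C@H](c1ccc(OC(=O)c3cc(O)c(O)c(O)c3)c(O)c1)[C@@H](O)C2)c1cc(O)c(O)c(O)c1 | target

**Step count**

Total: 13 steps. Longest linear sequence: 8 steps (3 → 4 → 5 → 6 → 7 → 14 → 15 → 17 → 18; the ring B branch from 8 is equally long).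

**Steps most likely to fail**

1. Step 12 (proposed new method). The borane may discriminate the two faces of the enol ether poorly, or in the opposite sense. The C3-borane may also undergo anti-elimination toward O1 and open ring C before it is oxidised. Fallback, from 15 back to 17, with known chemistry: racemic hydroboration of 15 with BH3·SMe2 in THF at 0 °C, followed by the same buffered H2O2 oxidation. This reaction type is known to turn 4H-flavenes into 2,3-trans-flavan-3-ols, and should give 17 as a racemate with its (2S,3R) enantiomer F1. The two are resolved by preparative HPLC on a polysaccharide chiral stationary phase, and 17 continues to step 13.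

2. Step 11. Hydride may be delivered to C2 in place of C4, the enol ether product may couple with unreacted cation, or residual acid may trigger over-reduction to the flavan. Fallback, from 14 back to 15:
   - The salt 14 is opened in MeCN/water buffered with NaOAc to the trans-chalcone 13, which is isolated this time.
   - The enone C=C of 13 is hydrogenated homogeneously (H2, RhCl(PPh3)3, benzene/EtOH), which leaves benzyl ethers alone, to give the dihydrochalcone F2.
   - Acid-catalysed cyclodehydration of its hemiketal (PPTS, toluene, 4 Å molecular sieves, 70 °C) gives 15.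
   
   The C4 hydrogens then come from alkene hydrogenation, so neither C2 attack nor cation–enol ether coupling can occur.

3. Step 10. The aldol condensation may stall, or the long exposure to HCl may cause loss of benzyl groups or cleavage of the activated aryl esters. Fallback, from 12 (with 7) back to 14:
   - α-Bromination of 12 (PhNMe3Br3, THF, 0 °C) gives the bromo ketone F3.
   - PPh3 (toluene, rt) gives the phosphonium bromide F4, and aqueous NaHCO3 converts it to the stabilised ylide F5.
   - Wittig olefination of 7 with F5 (toluene, 80 °C) gives chalcone 13 under neutral conditions.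
   - A short treatment of isolated 13 with dry HCl in EtOAc at 0 °C closes ring C to 14.

**Further compounds**

F1 | step 12 | (2S,3R)-enantiomer of 17 | O=C(Oc1cc(OCc3ccccc3)c2c(c1)O[C@@H](c1ccc(OC(=O)c3cc(OCc4ccccc4)c(OCc4ccccc4)c(OCc4ccccc4)c3)c(OCc3ccccc3)c1)[C@H](O)C2)c1cc(OCc2ccccc2)c(OCc2ccccc2)c(OCc2ccccc2)c1
F2 | step 11 | dihydrochalcone, 3-[2-(benzyloxy)-6-hydroxy-4-(tri-O-benzylgalloyloxy)phenyl]-1-[3-(benzyloxy)-4-(tri-O-benzylgalloyloxy)phenyl]propan-1-one | O=C(CCc1c(O)cc(OC(=O)c2cc(OCc3ccccc3)c(OCc3ccccc3)c(OCc3ccccc3)c2)cc1OCc1ccccc1)c1ccc(OC(=O)c2cc(OCc3ccccc3)c(OCc3ccccc3)c(OCc3ccccc3)c2)c(OCc2ccccc2)c1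
F3 | step 10 | 2-(benzyloxy)-4-(bromoacetyl)phenyl 3,4,5-tris(benzyloxy)benzoate | O=C(CBr)c1ccc(OC(=O)c2cc(OCc3ccccc3)c(OCc3ccccc3)c(OCc3ccccc3)c2)c(OCc2ccccc2)c1
F4 | step 10 | {2-[3-(benzyloxy)-4-(tri-O-benzylgalloyloxy)phenyl]-2-oxoethyl}triphenylphosphonium bromide | [Br-].O=C(C[P+](c1ccccc1)(c1ccccc1)c1ccccc1)c1ccc(OC(=O)c2cc(OCc3ccccc3)c(OCc3ccccc3)c(OCc3ccccc3)c2)c(OCc2ccccc2)c1
F5 | step 10 | 2-(benzyloxy)-4-[(triphenylphosphoranylidene)acetyl]phenyl 3,4,5-tris(benzyloxy)benzoate (stabilised ylide) | O=C(C=P(c1ccccc1)(c1ccccc1)c1ccccc1)c1ccc(OC(=O)c2cc(OCc3ccccc3)c(OCc3ccccc3)c(OCc3ccccc3)c2)c(OCc2ccccc2)c1
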